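The cyclohexane ring is closed by bonding the quaternary oxirane carbon C1 (bearing the CH2OBz arm C7) to the acetoxy carbon C2. The oxirane is read as a former C1=C6 alkene, so C7–C1(=C6)–C2(OH) is a Morita–Baylis–Hillman pattern: an intramolecular Nozaki–Hiyama–Kishi addition of an α-iodoacrylate carbon (C1) to an aldehyde (C2) forms the ring, the C2 stereocentre and the allylic alcohol that later directs epoxidation to its own face. The precursor is an acyclic iodoenoate aldehyde from D-xylose, which supplies C3, C4 and C5; a trans-acetonide on O4/O5 locks the half-chair and masks the final diol.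

Key step: step 8

Remark: locants C1–C7 and O2–O5 in the text are those of the target (C1 = quaternary oxirane carbon carrying C7H2OBz, C2/C3 = acetoxy carbons, C4/C5 = carbinol carbons, C6 = oxirane CH); sugar locants appear only inside compound names, and D-xylose is drawn in its open-chain form.

Step 1
Reactants: 1 D-xylose
Product: 2 D-xylose diethyl dithioacetal
Conditions: EtSH, conc. HCl, 0 °C
Reagents that add atoms: ethanethiol CCS
Why: Acid-catalysed dithioacetalisation opens the pyranose to the acyclic dithioacetal without touching a stereocentre.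

Step 2
Reactants: 2 D-xylose diethyl dithioacetal
Product: 3 2,3:4,5-di-O-isopropylidene-D-xylose diethyl dithioacetal
Conditions: 2,2-dimethoxypropane, TsOH (cat.), acetone, rt
Reagents that add atoms: 2,2-dimethoxypropane COC(C)(C)OC
Why: Acetonide formation under thermodynamic control should give the two dioxolanes of the acyclic threo,threo-tetrol (the trans ring on sugar O2/O3 and the terminal ring on sugar O4/O5), the usual pattern for pentose dithioacetals.

Step 3
Reactants: 3 2,3:4,5-di-O-isopropylidene-D-xylose diethyl dithioacetal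
Product: 4 2,3:4,5-di-O-isopropylidene-aldehydo-D-xylose
Conditions: I2, NaHCO3, acetone/H2O, 0 °C to rt
Reagents that add atoms: water O
Why: Iodine-mediated oxidative hydrolysis of the dithioacetal in bicarbonate buffer should release the aldehyde while both acetonides and the α-stereocentre stay intact.

Step 4
Reactants: 4 2,3:4,5-di-O-isopropylidene-aldehydo-D-xylose; 5 ethyl (triphenylphosphoranylidene)acetate
Product: 7 ethyl (Z)-2,3-dideoxy-2-iodo-4,5:6,7-di-O-isopropylidene-D-xylo-hept-2-enonate, via iodo ylide 6 (not isolated)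
Conditions: 5, NIS, CH2Cl2, −20 °C; then 4, −20 °C to rt
Reagents that add atoms: N-iodosuccinimide O=C1CCC(=O)N1I
Why: Wittig olefination with the iodinated stabilised ylide formed in situ should give the (Z)-α-iodoenoate (ester trans to the sugar chain), with no new stereocentre.

Step 5
Reactants: 7 ethyl (Z)-2,3-dideoxy-2-iodo-4,5:6,7-di-O-isopropylidene-D-xylo-hept-2-enonate
Product: 8 ethyl (Z)-2,3-dideoxy-2-iodo-4,5-O-isopropylidene-D-xylo-hept-2-enonate (6,7-diol)
Conditions: AcOH/H2O (4:1), 40 °C
Reagents that add atoms: none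
Why: Acid-catalysed acetal hydrolysis should be selective for the terminal dioxolane, which is cleaved faster than the internal trans-disubstituted one.

Step 6
Reactants: 8 ethyl (Z)-2,3-dideoxy-2-iodo-4,5-O-isopropylidene-D-xylo-hept-2-enonate
Product: 10 ethyl (Z)-6-O-acetyl-2,3-dideoxy-2-iodo-4,5-O-isopropylidene-7-O-triethylsilyl-D-xylo-hept-2-enonate, via primary triethylsilyl ether 9 (not isolated)
Conditions: TESCl (1.05 equiv), pyridine, CH2Cl2, −40 °C; then Ac2O, DMAP (cat.), 0 °C to rt
Reagents that add atoms: chlorotriethylsilane CC[Si](Cl)(CC)CC; acetic anhydride CC(=O)OC(C)=O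
Why: Kinetic silylation should take the primary hydroxyl and the ensuing DMAP-catalysed acylation the secondary one, so the future C3 oxygen is capped before any acyl migration is possible.

Step 7
Reactants: 10 ethyl (Z)-6-O-acetyl-2,3-dideoxy-2-iodo-4,5-O-isopropylidene-7-O-triethylsilyl-D-xylo-hept-2-enonate
Product: 11 ethyl (Z)-6-acetoxy-2-iodo-4,5-(isopropylidenedioxy)-7-oxohept-2-enoate (D-xylo configuration at C4–C6 of the heptenoate)
Conditions: (COCl)2, DMSO, CH2Cl2, −78 to −30 °C; then iPr2NEt, −78 to 0 °C
Reagents that add atoms: none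
Why: Swern oxidation cleaves a primary triethylsilyl ether and oxidises it in the same pot, so the α-acetoxy aldehyde should form without a free primary alcohol and, with a hindered amine at low temperature, without epimerisation.

Step 8
Reactants: 11 ethyl (Z)-6-acetoxy-2-iodo-4,5-(isopropylidenedioxy)-7-oxohept-2-enoate
Product: 12 ethyl 3-acetoxy-2-hydroxy-4,5-(isopropylidenedioxy)cyclohex-6-ene-1-carboxylate (target locants; O2, O3, O4, O5 all-trans, configuration at C2–C5 as in the target)
Conditions: CrCl2 (8 equiv), NiCl2 (2 mol%), degassed DMSO/THF, rt, 0.005 M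
Reagents that add atoms: none
Why: Divalent chromium, with NiCl2 catalysing insertion into the C–I bond, converts the α-iodoenoate into an α-chromio acrylate (a chromium allenolate) that adds to the tethered aldehyde, and aqueous work-up gives the cyclic Morita–Baylis–Hillman-type alcohol. The closest known reaction type is the intramolecular Nozaki–Hiyama–Kishi closure of halovinyl aldehydes to carbasugar cyclohexenols, here with a Reformatsky-like nucleophile. The cyclohexene ring closes in the 6-exo-trig mode by forming the C1–C2 bond, with C1=C6 ending endocyclic. The new stereocentre C2 is under substrate control: the trans-dioxolane on O4/O5 forces a half-chair with the C3, C4 and C5 oxygens equatorial, and the aldehyde oxygen, held by the same chromium as the ester oxygen, should sit pseudo-equatorial on the outside of the forming ring, trans to the C3 acetate. This facial preference is the least secure element of the route and is backed by the first fallback. The step also needs cyclisation to outrun protodeiodination and dimerisation, which the six-membered closure and high dilution should secure, while acetate, ester and acetonide are inert to CrCl2.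

Step 9
Reactants: 12 ethyl 3-acetoxy-2-hydroxy-4,5-(isopropylidenedioxy)cyclohex-6-ene-1-carboxylate
Product: 13 1-(hydroxymethyl)-4,5-(isopropylidenedioxy)cyclohex-6-ene-2,3-diol (target locants; all-trans)
Conditions: iBu2AlH (6 equiv), CH2Cl2, −78 to 0 °C; aqueous potassium sodium tartrate work-up
Reagents that add atoms: none
Why: Hydride reduction with iBu2AlH should convert the enoate by 1,2-addition into the primary allylic alcohol C7 and remove the temporary C3 acetate in the same operation, leaving the acetonide and all stereocentres untouched.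

Step 10
Reactants: 13 1-(hydroxymethyl)-4,5-(isopropylidenedioxy)cyclohex-6-ene-2,3-diol
Product: 14 [2,3-dihydroxy-4,5-(isopropylidenedioxy)cyclohex-6-en-1-yl]methyl benzoate (target locants)
Conditions: BzCl (1.05 equiv), pyridine, CH2Cl2, −40 °C
Reagents that add atoms: benzoyl chloride O=C(Cl)c1ccccc1
Why: Chemoselective acylation: at low temperature the primary allylic hydroxyl should be benzoylated well ahead of the two secondary ring hydroxyls.

Step 11
Reactants: 14 [2,3-dihydroxy-4,5-(isopropylidenedioxy)cyclohex-6-en-1-yl]methyl benzoate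
Product: 15 1,6-epoxide of 14 (oxirane cis to the C2 hydroxyl and trans to O5)
Conditions: mCPBA, CH2Cl2, 0 °C to rt
Reagents that add atoms: mCPBA O=C(OO)c1cccc(Cl)c1
Why: Henbest hydroxyl-directed peracid epoxidation: the locked pseudo-equatorial C2 hydroxyl hydrogen-bonds the peracid and should deliver oxygen to its own face, which is also anti to the allylic C5 oxygen, so C1 and C6 are set together.

Step 12
Reactants: 15 1,6-epoxide of 14
Product: 16 2,3-di-O-acetate of 15 (4,5-O-isopropylidene derivative of the target)
Conditions: Ac2O, pyridine, DMAP (cat.), CH2Cl2, 0 °C to rt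
Reagents that add atoms: acetic anhydride CC(=O)OC(C)=O
Why: DMAP-catalysed acetylation should esterify both secondary hydroxyls at C2 and C3, while the cis-epoxy alcohol has no anti alkoxide for a Payne rearrangement.

Step 13
Reactants: 16 2,3-di-O-acetate of 15
Product: 17 [(1S,2R,3S,4R,5R,6S)-2,3-bis(acetyloxy)-4,5-dihydroxy-7-oxabicyclo[4.1.0]heptan-1-yl]methyl benzoate (target)
Conditions: AcOH/H2O (4:1), 45 °C
Reagents that add atoms: none
Why: Acid-catalysed acetal hydrolysis: the strained trans-fused dioxolane should be cleaved under mild aqueous acid that leaves the two acetates, the benzoate and the electron-poor oxirane intact.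

Compound list

1 | D-xylose (drawn as the open-chain aldehydo form) | O=C[C@H](O)[C@@H](O)[C@H](O)CO | starting material
2 | D-xylose diethyl dithioacetal | CCSC(SCC)[C@H](O)[C@@H](O)[C@H](O)CO | intermediate
3 | 2,3:4,5-di-O-isopropylidene-D-xylose diethyl dithioacetal | CCSC(SCC)[C@@H]1OC(C)(C)O[C@H]1[C@H]1COC(C)(C)O1 | intermediate
4 | 2,3:4,5-di-O-isopropylidene-aldehydo-D-xylose | O=C[C@@H]1OC(C)(C)O[C@H]1[C@H]1COC(C)(C)O1 | intermediate
5 | ethyl (triphenylphosphoranylidene)acetate | CCOC(=O)C=P(c1ccccc1)(c1ccccc1)c1ccccc1 | starting material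
6 | ethyl iodo(triphenylphosphoranylidene)acetate (iodo ylide, formed in situ) | CCOC(=O)C(I)=P(c1ccccc1)(c1ccccc1)c1ccccc1 | intermediate
7 | ethyl (Z)-2,3-dideoxy-2-iodo-4,5:6,7-di-O-isopropylidene-D-xylo-hept-2-enonate | CCOC(=O)/C(I)=C/[C@@H]1OC(C)(C)O[C@H]1[C@H]1COC(C)(C)O1 | intermediate
8 | ethyl (Z)-2,3-dideoxy-2-iodo-4,5-O-isopropylidene-D-xylo-hept-2-enonate (6,7-diol) | CCOC(=O)/C(I)=C/[C@@H]1OC(C)(C)O[C@H]1[C@H](O)CO | intermediate
9 | 7-O-triethylsilyl ether of 8 (primary silyl ether, formed in situ) | CCOC(=O)/C(I)=C/[C@@H]1OC(C)(C)O[C@H]1[C@H](O)CO[Si](CC)(CC)CC | intermediate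
10 | ethyl (Z)-6-O-acetyl-2,3-dideoxy-2-iodo-4,5-O-isopropylidene-7-O-triethylsilyl-D-xylo-hept-2-enonate | CCOC(=O)/C(I)=C/[C@@H]1OC(C)(C)O[C@H]1[C@H](OC(C)=O)CO[Si](CC)(CC)CC | intermediate
11 | ethyl (Z)-6-acetoxy-2-iodo-4,5-(isopropylidenedioxy)-7-oxohept-2-enoate, D-xylo configuration at C4–C6 | CCOC(=O)/C(I)=C/[C@@H]1OC(C)(C)O[C@H]1[C@H](OC(C)=O)C=O | intermediate
12 | ethyl 3-acetoxy-2-hydroxy-4,5-(isopropylidenedioxy)cyclohex-6-ene-1-carboxylate (target locants; 2,3-trans, 3,4-trans, 4,5-trans; C2–C5 as in the target) | CC(=O)O[C@H]1[C@@H]2OC(C)(C)O[C@H]2C=C(C(=O)OCC)[C@@H]1O | intermediate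
13 | 1-(hydroxymethyl)-4,5-(isopropylidenedioxy)cyclohex-6-ene-2,3-diol (target locants; all-trans, C2–C5 as in the target) | O[C@H]1[C@@H]2OC(C)(C)O[C@H]2C=C(CO)[C@@H]1O | intermediate
14 | [2,3-dihydroxy-4,5-(isopropylidenedioxy)cyclohex-6-en-1-yl]methyl benzoate (target locants; all-trans) | O[C@H]1[C@@H]2OC(C)(C)O[C@H]2C=C(COC(=O)c3ccccc3)[C@@H]1O | intermediate
15 | 1,6-epoxide of 14, oxirane cis to the C2 hydroxyl and trans to O5 | O[C@H]1[C@@H]2OC(C)(C)O[C@H]2[C@@H]3O[C@]3(COC(=O)c4ccccc4)[C@@H]1O | intermediate
16 | 2,3-di-O-acetate of 15 (4,5-O-isopropylidene derivative of the target) | CC(=O)O[C@H]1[C@@H]2OC(C)(C)O[C@H]2[C@@H]3O[C@]3(COC(=O)c4ccccc4)[C@@H]1OC(C)=O | intermediate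
17 | [(1S,2R,3S,4R,5R,6S)-2,3-bis(acetyloxy)-4,5-dihydroxy-7-oxabicyclo[4.1.0]heptan-1-yl]methyl benzoate | CC(=O)O[C@H]1[C@H](O)[C@@H](O)[C@@H]2O[C@]2(COC(=O)c2ccccc2)[C@@H]1OC(C)=O | target

Total step count: 13. Longest linear sequence: 13 steps (1 to 17).

Steps most likely to fail

Step 8. The aldehyde may be attacked on its other face, giving the C2 epimer, or the organochromium may be protonated before it cyclises. The fallback sets out from 11 and comes back at 14; it sets C2 by ketone reduction instead of by the carbon–carbon bond formation. The cyclisation is run as in step 8, and whatever C2 epimer forms, the 2-epi cyclohexenol ester F1, is reduced with iBu2AlH to the 2-epi triol F2 and benzoylated at the primary hydroxyl to the 2-epi benzoate F3. MnO2 (CH2Cl2, rt) should then oxidise only the allylic C2 carbinol to the hydroxy enone F4. Luche reduction (NaBH4, CeCl3·7H2O, MeOH, −78 °C) should add hydride axially and give the pseudo-equatorial alcohol with O2 trans to O3, which is 14. Any 14 present in the mixture passes through F4 in the same way.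

Step 6. Silylation may not discriminate the two hydroxyls cleanly, and in step 7 the acetate may migrate or the α-centre epimerise. The fallback sets out from 8 and comes back at 11; it replaces silyl differentiation by regioselective acylation through a cyclic orthoester. Trimethyl orthoacetate with PPTS (cat.) in CH2Cl2 should give the cyclic methyl orthoacetate F5. Kinetic hydrolysis with aqueous AcOH at rt should open it to the secondary acetate with a free primary hydroxyl, the hydroxy acetate F6. Immediate Dess–Martin oxidation (CH2Cl2, 0 °C) then gives 11.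

Step 11. The trisubstituted alkene, flanked by three allylic C–O bonds, may react sluggishly with the peracid, and facial control may erode. The fallback sets out from 13 and comes back at 15; it reverses the order of benzoylation and epoxidation and delivers the oxygen from a metal alkoxide. Triol 13, whose alkene is not yet deactivated by the allylic benzoate, is treated with VO(acac)2 (cat.) and tBuOOH (CH2Cl2, 0 °C to rt). The vanadate bound to the primary C7 hydroxyl and chelated by the C2 hydroxyl should deliver oxygen to the face of O2 and give the epoxy triol F7. BzCl/pyridine at −40 °C should then acylate only the primary hydroxyl to give 15.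

Further compounds

F1 | step 8 | ethyl 3-acetoxy-2-hydroxy-4,5-(isopropylidenedioxy)cyclohex-6-ene-1-carboxylate, C2 epimer of 12 (O2 cis to O3) | CC(=O)O[C@H]1[C@@H]2OC(C)(C)O[C@H]2C=C(C(=O)OCC)[C@H]1O
F2 | step 8 | 1-(hydroxymethyl)-4,5-(isopropylidenedioxy)cyclohex-6-ene-2,3-diol, C2 epimer of 13 | O[C@H]1[C@@H]2OC(C)(C)O[C@H]2C=C(CO)[C@H]1O
F3 | step 8 | [2,3-dihydroxy-4,5-(isopropylidenedioxy)cyclohex-6-en-1-yl]methyl benzoate, C2 epimer of 14 | O[C@H]1[C@@H]2OC(C)(C)O[C@H]2C=C(COC(=O)c3ccccc3)[C@H]1O
F4 | step 8 | [3-hydroxy-4,5-(isopropylidenedioxy)-2-oxocyclohex-6-en-1-yl]methyl benzoate (enone, target locants) | O[C@H]1[C@@H]2OC(C)(C)O[C@H]2C=C(COC(=O)c3ccccc3)C1=O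
F5 | step 6 | 6,7-O-(1-methoxyethylidene) cyclic orthoacetate of 8 | CCOC(=O)/C(I)=C/[C@@H]1OC(C)(C)O[C@H]1[C@H]1COC(C)(OC)O1
F6 | step 6 | ethyl (Z)-6-O-acetyl-2,3-dideoxy-2-iodo-4,5-O-isopropylidene-D-xylo-hept-2-enonate (free 7-hydroxyl) | CCOC(=O)/C(I)=C/[C@@H]1OC(C)(C)O[C@H]1[C@H](OC(C)=O)CO
F7 | step 11 | 1,6-epoxide of triol 13 (oxirane cis to the C2 hydroxyl) | O[C@H]1[C@@H]2OC(C)(C)O[C@H]2[C@@H]3O[C@]3(CO)[C@@H]1O
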